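Between the first two readings of the zeta run, 79.3 % of the substrate consumed turns into side product, at a mean [rival reagent] of 0.0518 M.

the same everywhere: gas 6.8 mM (held)
- zeta: substrate 0.050 M; rival reagent 0.075 M; run made earlier
- gamma: substrate 0.050 M; rival reagent 0.037 M; run made earlier
- beta: substrate 0.050 M; rival reagent 0.056 M; run made earlier
- alpha: substrate 0.075 M; rival reagent 0.075 M; run made earlier
- south: substrate 0.050 M; rival reagent 0.0750 M; everything together at the start; time 6.0 min
- east: substrate 0.050 M; rival reagent 0.0750 M (fed, over 2.5 min); all else is in the flask from the start; the feed brings no volume worth counting; time 6.0 min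
- west: substrate 0.050 M (fed, over 2.5 min); rival reagent 0.0750 M; all else is in the flask from the start; the feed brings no volume worth counting; time 6.0 min

| run | time / min | side product / % | target / % |
|---|---|---|---|
| zeta | 0.667 | 37.7 | 6.4 |
| zeta | 1.33 | 54.9 | 10.9 |
| zeta | 2.00 | 64.8 | 12.2 |
| zeta | 2.50 | 69.2 | 13.6 |
| zeta | 3.00 | 73.3 | 12.3 |
| zeta | 4.00 | 79.0 | 11.5 |
| gamma | 0.417 | 15.1 | 4.3 |
| gamma | 0.667 | 20.6 | 7.3 |
| gamma | 1.00 | 26.7 | 10.3 |
| gamma | 2.00 | 39.9 | 19.6 |
| gamma | 3.00 | 45.2 | 23.6 |
| gamma | 5.00 | 52.9 | 28.1 |
| beta | 0.833 | 34.1 | 9.0 |
| beta | 1.50 | 47.5 | 12.2 |
| beta | 2.50 | 58.0 | 17.2 |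
| beta | 3.00 | 61.9 | 16.7 |
| beta | 4.00 | 66.2 | 18.6 |
| beta | 5.00 | 70.2 | 16.4 |
| alpha | 1.00 | 44.1 | 8.5 |
| alpha | 2.00 | 59.9 | 13.8 |
| alpha | 3.00 | 65.9 | 15.8 |
| alpha | 4.00 | 69.9 | 17.4 |
| alpha | 5.00 | 72.9 | 17.0 |

(scatter of a reading: 0.5 percentage points)

- at the start none of the gas is in solution
- a reading or a percentage of target counts all its forms, free or not

* the flask that comes out highest in amount of side product, in percent of the substrate charged; "all alike" if 1.5 percentage points covers them all (south / east / west / all alike)
* amount of side product at the end, in percent of the substrate charged, south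
* amount of side product at the end, in percent of the substrate charged, east
* amount of side product at the end, in percent of the substrate charged, west

With the fall of substrate over that interval, this reads as 11.3 /M/min: the side constant, side product formed per minute per [substrate] and per [rival reagent]. I use it as a side half-life, the pseudo-first-order time in which substrate halves through rival reagent alone at a held [rival reagent].

Does the order of addition count? South at its charge has a side half-life of 0.816 min, shorter than the feed of 2.5 min, so it can.

What does substrate meet during the feed in east? With none consumed, the mean [rival reagent] is 0.0375 M, close to the gamma charge, so I let gamma stand in. Halfway between its readings at 2.00 min and 3.00 min stand 42.5 % side product and 35.8 % substrate.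

What becomes of that substrate in east? The early share does not carry over to late times: between 2.00 min and 4.00 min of the zeta run, side product gains 14 percentage points while the target reading goes from 12.2 % to 11.5 %, a read share of 105 %. So after the feed I count substrate lost as side product one for one. [Rival reagent] is then 0.0537 M, which gives a side half-life of 1.14 min at that held value, and over the remaining 3.50 min substrate falls to 11.9 % of that amount. My east ends near 74.1 %.

South has the zeta charge; from its last reading, the same constant gives 84.2 %. West's substrate spends a mean 4.75 min in the flask, and that line gives 81.0 %. So I put south highest.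

The forecast also names south, with 85 %, 81 % for east and 83.5 % for west, holding for east “so more target forms, though some is later lost”; on east my figure differs.

South gives 85.9 %, east 71.5 % and west 78.5 %.

    crystals ⇌ target, rate k1*(cs1 - [target]) while solid is left; crystals form when [target] > cs1 (solubility = 3.90 mM, k = 0.300 /s)
    gas ⇌ partner, rate k2*(csat - [partner]) (kL = 0.0480 /s)
    substrate + partner ⇌ target (K = 65.0 /M, k = 1.00 /M/s)
    substrate + rival reagent → side product (k = 0.190 /M/s)

Over the first 2.5 min the mean [rival reagent] is 0.0280 M in east and 0.0511 M in south. A neighbour of east charged with 0.019 M of rival reagent keeps 30 % of it at 6.00 min, which is 0.005720 M. Its side half-life is then 10.7 min, longer than the run, and that flask ends at 26.6 % side product.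

The data were generated by integration for an exercise, and the scatter is random.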